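**Retrosynthetic overview**
1. The target comes from its C1 ketone by hydride reduction. The cinnamate comes from an acrylate by Heck arylation with iodobenzene. The acrylate comes from a trans-decalin-1,4-dione by MeLi addition at C4 and acylation of the alkoxide in the same flask.
2. Ring B is closed last, by ring-closing metathesis of an allyl arm on C10 and a 2-isopropylallyl arm on C5. A temporary C2=C3 double bond leaves C5 as the only enolisable carbon for that alkylation.
3. The quaternary carbon C10 is set by decarboxylative asymmetric allylation of a regiodefined enol carbonate of ring A.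
4. Ring A is made first, by one-carbon ring expansion of 2-methylcyclopentane-1,3-dione to the cyclohexane-1,4-dione. The expansion runs through a zinc cyclopropanolate, amounts to a net 1,2-acyl shift, and the enolate is trapped as it forms.

Numbering note: C1 to C10 are the eudesmane positions of the target. C1 is the carbinol carbon, C4 the ester carbon, C5 the ring-fusion CH, C7=C8 the alkene and C10 the quaternary carbon.
Assumption: (S)-t-BuPHOX delivers allyl to the same enolate face as it does with the allyl enol carbonate of 2-methylcyclohexanone. If the sense were opposite, (R)-t-BuPHOX would be used.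

Step 1
Reactants: 1 2-methylcyclopentane-1,3-dione; 2 diiodomethane; 3 allyl chloroformate
Product: 6 2-methyl-4-oxocyclohex-1-en-1-yl prop-2-en-1-yl carbonate, via zinc cyclopropanolate 4 (not isolated), via zinc enolate 5 (not isolated)
Conditions: Et2Zn (2.1 equiv), 2 (1.0 equiv), CH2Cl2, 0 °C to rt; then TMEDA, 3 (1.3 equiv), −20 °C to rt; aq NH4Cl
Reagents that add atoms: none
Why: Proposed new method: the zinc enolate of 1 attacks the electrophilic carbenoid EtZnCH2I through its central carbon, the resulting β-zincio ketone closes onto one carbonyl to the donor–acceptor cyclopropanolate 4, and strain-driven retro-aldol cleavage of the ring-fusion bond (a net 1,2-acyl shift from C10 to the new CH2, C5) enlarges the five-membered 1,3-dione to the six-membered 1,4-dione as the single tetrasubstituted enolate 5, which is too hindered for C-acylation and is O-acylated by 3, the closest known reaction type being the zinc-carbenoid chain extension of acyclic β-keto esters and β-diketones to γ-dicarbonyl compounds, which has not been shown as a ring enlargement of a cyclic 2-alkyl-1,3-dione with capture of the enolate as an enol carbonate.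

Step 2
Reactants: 6 2-methyl-4-oxocyclohex-1-en-1-yl prop-2-en-1-yl carbonate
Product: 7 (2R)-2-methyl-2-(prop-2-en-1-yl)cyclohexane-1,4-dione
Conditions: Pd2(dba)3 (2.5 mol %), (S)-t-BuPHOX (6.25 mol %), toluene, 25 °C
Reagents that add atoms: none
Why: In this decarboxylative asymmetric allylic alkylation (Tsuji type) zerovalent palladium ionises the allyl carbonate, CO2 is lost, and the regiodefined enolate couples with the π-allyl ligand inside the chiral P,N pocket, which sets the (R)-quaternary carbon C10 in about 90 % ee without enolate scrambling.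

Step 3
Reactants: 7 (2R)-2-methyl-2-(prop-2-en-1-yl)cyclohexane-1,4-dione
Product: 8 (5R)-5-methyl-5-(prop-2-en-1-yl)cyclohex-2-ene-1,4-dione
Conditions: 2-iodoxybenzoic acid (1.5 equiv), DMSO, 70 °C
Reagents that add atoms: none
Why: In this ketone dehydrogenation with 2-iodoxybenzoic acid only the C2–C3 pair has hydrogens on both carbons next to the carbonyls, so one enedione forms, it cannot aromatise because C10 is quaternary, C10 is untouched, and C5 becomes the only enolisable carbon.

Step 4
Reactants: 9 2,3-dimethylbut-1-ene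
Product: 10 2-(chloromethyl)-3-methylbut-1-ene
Conditions: N-chlorosuccinimide (1.05 equiv), PhSeCl (5 mol %), CH2Cl2, 25 °C
Reagents that add atoms: N-chlorosuccinimide, O=C1CCC(=O)N1Cl
Why: In this selenium-catalysed ene-type allylic chlorination the electrophile adds to the terminal CH2 and the double bond is re-formed towards the unhindered methyl group rather than the isopropyl methine, which gives the 2-isopropylallyl chloride and creates no stereocentre.

Step 5
Reactants: 8 (5R)-5-methyl-5-(prop-2-en-1-yl)cyclohex-2-ene-1,4-dione; 10 2-(chloromethyl)-3-methylbut-1-ene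
Product: 12 (5R,6R)-5-methyl-6-(3-methyl-2-methylidenebutyl)-5-(prop-2-en-1-yl)cyclohex-2-ene-1,4-dione, via lithium dienolate 11 (not isolated)
Conditions: LiN(SiMe3)2 (1.05 equiv), THF/DMPU, −78 °C; then 10 (1.3 equiv), Bu4NI (10 mol %), −78 to −20 °C
Reagents that add atoms: none
Why: In this kinetic cross-conjugated enolate alkylation 11 forms regiospecifically because C5 carries the only acidic sp3 C–H bonds, and the allylic halide approaches anti to the larger allyl arm on C10 to give mainly the 5,6-trans (6R) product, while any C5 epimer is corrected in step 6 because this centre stays epimerisable.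

Step 6
Reactants: 12 (5R,6R)-5-methyl-6-(3-methyl-2-methylidenebutyl)-5-(prop-2-en-1-yl)cyclohex-2-ene-1,4-dione
Product: 14 (4aR,8aR)-4a-methyl-7-(propan-2-yl)-2,3,4a,5,8,8a-hexahydronaphthalene-1,4-dione, via bicyclic enedione 13 (not isolated)
Conditions: second-generation Grubbs catalyst (5 mol %), toluene, 80 °C; then AcOH, Zn dust (5 equiv), 25 °C, then 70 °C; recrystallise to raise ee
Reagents that add atoms: none
Why: Ring-closing metathesis of the monosubstituted and the 1,1-disubstituted alkene closes ring B as the trisubstituted C7=C8 alkene with loss of ethene (the electron-poor ring enedione alkene is inert), Zn/AcOH then reduces only the enedione C2=C3 bond by electron transfer, and warm AcOH equilibrates C5 next to the C4 carbonyl to the more stable trans-fused (8aR) dione, in which the axial angular methyl faces only two syn-axial hydrogens.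

Step 7
Reactants: 14 (4aR,8aR)-4a-methyl-7-(propan-2-yl)-2,3,4a,5,8,8a-hexahydronaphthalene-1,4-dione; 15 acryloyl chloride
Product: 17 (1S,4aR,8aR)-1,4a-dimethyl-4-oxo-7-(propan-2-yl)-1,2,3,4,4a,5,8,8a-octahydronaphthalen-1-yl prop-2-enoate, via lithium alkoxide 16 (not isolated)
Conditions: MeLi (1.05 equiv), Et2O/THF, −78 °C; then 15 (1.5 equiv), −78 to 0 °C
Reagents that add atoms: methyllithium, [Li]C
Why: In this 1,2-addition followed by acylation in the same flask the C4 carbonyl next to the ring-fusion CH is much less hindered than the neopentyl C1 carbonyl, and MeLi enters it equatorially from the α face because the axial β path is blocked by the syn-axial C10 methyl, which sets C4 (S, methyl α, oxygen β and axial) and gives alkoxide 16 for direct esterification by 15.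

Step 8
Reactants: 17 (1S,4aR,8aR)-1,4a-dimethyl-4-oxo-7-(propan-2-yl)-1,2,3,4,4a,5,8,8a-octahydronaphthalen-1-yl prop-2-enoate; 18 iodobenzene
Product: 19 (1S,4aR,8aR)-1,4a-dimethyl-4-oxo-7-(propan-2-yl)-1,2,3,4,4a,5,8,8a-octahydronaphthalen-1-yl (2E)-3-phenylprop-2-enoate
Conditions: 18 (1.2 equiv), Pd(OAc)2 (5 mol %), P(o-tol)3 (10 mol %), NaOAc (1.5 equiv), DMF, 80 °C
Reagents that add atoms: none
Why: In this Mizoroki–Heck arylation the aryl-palladium species adds to the unhindered terminal carbon of the acrylate and syn β-hydride elimination gives only the E-cinnamate, while the trisubstituted C7=C8 alkene, the ketone and the stereocentres are not touched.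

Step 9
Reactants: 19 (1S,4aR,8aR)-1,4a-dimethyl-4-oxo-7-(propan-2-yl)-1,2,3,4,4a,5,8,8a-octahydronaphthalen-1-yl (2E)-3-phenylprop-2-enoate
Product: 20 (1S,4R,4aR,8aR)-4-hydroxy-1,4a-dimethyl-7-(propan-2-yl)-1,2,3,4,4a,5,8,8a-octahydronaphthalen-1-yl (2E)-3-phenylprop-2-enoate
Conditions: NaBH4 (1 equiv), CeCl3·7H2O (1 equiv), MeOH, −20 °C
Reagents that add atoms: none
Why: In this Luche-type carbonyl reduction hydride attacks the C1 ketone axially from the α face, opposite the axial C10 methyl, to give the equatorial 1β alcohol (R at C1), and the cinnamate ester is inert under these conditions.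

**Compound list**
1 | 2-methylcyclopentane-1,3-dione | CC1C(=O)CCC1=O | starting material
2 | diiodomethane | ICI | starting material
3 | allyl chloroformate | C=CCOC(=O)Cl | starting material
4 | ethylzinc 5-methyl-4-oxobicyclo[3.1.0]hexan-1-olate | CC[Zn]OC12CCC(=O)C1(C)C2 | intermediate
5 | ethylzinc 2-methyl-4-oxocyclohex-1-en-1-olate | CC[Zn]OC1=C(C)CC(=O)CC1 | intermediate
6 | 2-methyl-4-oxocyclohex-1-en-1-yl prop-2-en-1-yl carbonate | C=CCOC(=O)OC1=C(C)CC(=O)CC1 | intermediate
7 | (2R)-2-methyl-2-(prop-2-en-1-yl)cyclohexane-1,4-dione | C=CC[C@@]1(C)C(=O)CCC(=O)C1 | intermediate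
8 | (5R)-5-methyl-5-(prop-2-en-1-yl)cyclohex-2-ene-1,4-dione | C=CC[C@@]1(C)C(=O)C=CC(=O)C1 | intermediate
9 | 2,3-dimethylbut-1-ene | C=C(C)C(C)C | starting material
10 | 2-(chloromethyl)-3-methylbut-1-ene | C=C(CCl)C(C)C | intermediate
11 | lithium dienolate of 8 (O on C4, C4=C5) | C=CC[C@@]1(C)C(=O)C=CC([O-])=C1.[Li+] | intermediate
12 | (5R,6R)-5-methyl-6-(3-methyl-2-methylidenebutyl)-5-(prop-2-en-1-yl)cyclohex-2-ene-1,4-dione | C=CC[C@@]1(C)C(=O)C=CC(=O)[C@@H]1CC(=C)C(C)C | intermediate
13 | (4aR,8aR)-4a-methyl-7-(propan-2-yl)-4a,5,8,8a-tetrahydronaphthalene-1,4-dione | CC(C)C1=CC[C@@]2(C)C(=O)C=CC(=O)[C@@H]2C1 | intermediate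
14 | (4aR,8aR)-4a-methyl-7-(propan-2-yl)-2,3,4a,5,8,8a-hexahydronaphthalene-1,4-dione | CC(C)C1=CC[C@@]2(C)C(=O)CCC(=O)[C@@H]2C1 | intermediate
15 | acryloyl chloride | C=CC(=O)Cl | starting material
16 | lithium (1S,4aR,8aR)-1,4a-dimethyl-4-oxo-7-(propan-2-yl)-1,2,3,4,4a,5,8,8a-octahydronaphthalen-1-olate | CC(C)C1=CC[C@@]2(C)C(=O)CC[C@](C)([O-])[C@@H]2C1.[Li+] | intermediate
17 | (1S,4aR,8aR)-1,4a-dimethyl-4-oxo-7-(propan-2-yl)-1,2,3,4,4a,5,8,8a-octahydronaphthalen-1-yl prop-2-enoate | CC(C)C1=CC[C@@]2(C)C(=O)CC[C@](C)(OC(=O)C=C)[C@@H]2C1 | intermediate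
18 | iodobenzene | Ic1ccccc1 | starting material
19 | (1S,4aR,8aR)-1,4a-dimethyl-4-oxo-7-(propan-2-yl)-1,2,3,4,4a,5,8,8a-octahydronaphthalen-1-yl (2E)-3-phenylprop-2-enoate | CC(C)C1=CC[C@@]2(C)C(=O)CC[C@](C)(OC(=O)/C=C/c3ccccc3)[C@@H]2C1 | intermediate
20 | (1S,4R,4aR,8aR)-4-hydroxy-1,4a-dimethyl-7-(propan-2-yl)-1,2,3,4,4a,5,8,8a-octahydronaphthalen-1-yl (2E)-3-phenylprop-2-enoate | CC(C)C1=CC[C@@]2(C)[C@H](O)CC[C@](C)(OC(=O)/C=C/c3ccccc3)[C@@H]2C1 | target

**Step count**
Total steps: 9. Longest linear sequence: 8 (steps 1, 2, 3, 5, 6, 7, 8 and 9, starting from 1).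

**Steps most likely to fail**

Step 1 (the proposed new step). The risks are these:
- O-methylenation of the cyclic enolate instead of C-attack.
- C-acylation of 5 instead of O-acylation.
- Cyclopropanation of the allyl group by carbenoid left in the flask.

The fallback uses known chemistry, sets out from 1 and comes back at 7. Compound 1 is C-alkylated with CH2Br2 (NaH, THF/HMPA) to 2-(bromomethyl)-2-methylcyclopentane-1,3-dione F1. Its primary radical (Bu3SnH, AIBN, benzene, 80 °C) undergoes the Dowd–Beckwith radical ring expansion to 2-methylcyclohexane-1,4-dione F2. The unhindered carbonyl is masked (ethylene glycol, TsOH) as 7-methyl-1,4-dioxaspiro[4.5]decan-8-one F3. TMSCl, NaI and Et3N give the more substituted enol ether trimethyl[(7-methyl-1,4-dioxaspiro[4.5]dec-7-en-8-yl)oxy]silane F4. MeLi and then 3 give 7-methyl-1,4-dioxaspiro[4.5]dec-7-en-8-yl prop-2-en-1-yl carbonate F5. Pd2(dba)3 with (S)-t-BuPHOX gives (7R)-7-methyl-7-(prop-2-en-1-yl)-1,4-dioxaspiro[4.5]decan-8-one F6. Aqueous HCl in THF then releases 7.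

Step 5. The risks are self-Michael addition of the enedione enolate, electron transfer from the amide base, and slow reaction at the neopentyl carbon C5. The fallback replaces the polar C5–C6 bond formation with a radical one; it sets out from 8 and 10 and comes back at 12. Compound 8 is soft-enolised (TBSOTf, Et3N) to (6R)-4-[(tert-butyldimethylsilyl)oxy]-6-methyl-6-(prop-2-en-1-yl)cyclohexa-2,4-dien-1-one F7. N-Bromosuccinimide converts this to (5S)-6-bromo-5-methyl-5-(prop-2-en-1-yl)cyclohex-2-ene-1,4-dione F8, in which the quaternary centre is spatially unchanged. Compound 10 and Bu3SnLi give tributyl(3-methyl-2-methylidenebutyl)stannane F9. Keck radical allylation of F8 with F9 (AIBN, benzene, 80 °C) gives 12.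

Step 7. The risks are attack at or enolisation of the C1 ketone and slow acylation of the axial tertiary alkoxide. The fallback separates the two carbonyl groups with protecting groups; it sets out from 14 and comes back at 20. Ethylene glycol and TsOH ketalise only the less hindered C4 carbonyl to give the C4 mono(ethylene ketal) of 14 F10. NaBH4 gives its 1β-alcohol F11. TBSOTf with 2,6-lutidine, then aqueous acid in acetone, gives the 1β-O-TBS 4-ketone F12. MeLi and then 15 give the 1β-O-TBS 4β-acrylate F13. Heck arylation with 18 gives the 1β-O-TBS 4β-cinnamate F14. HF·pyridine then gives 20.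

**Further compounds**
F1 | step 1 | 2-(bromomethyl)-2-methylcyclopentane-1,3-dione | CC1(CBr)C(=O)CCC1=O
F2 | step 1 | 2-methylcyclohexane-1,4-dione | CC1CC(=O)CCC1=O
F3 | step 1 | 7-methyl-1,4-dioxaspiro[4.5]decan-8-one | CC1CC2(CCC1=O)OCCO2
F4 | step 1 | trimethyl[(7-methyl-1,4-dioxaspiro[4.5]dec-7-en-8-yl)oxy]silane | C[Si](C)(C)OC1=C(C)CC2(CC1)OCCO2
F5 | step 1 | 7-methyl-1,4-dioxaspiro[4.5]dec-7-en-8-yl prop-2-en-1-yl carbonate | C=CCOC(=O)OC1=C(C)CC2(CC1)OCCO2
F6 | step 1 | (7R)-7-methyl-7-(prop-2-en-1-yl)-1,4-dioxaspiro[4.5]decan-8-one | C=CC[C@@]1(C)C(=O)CCC2(C1)OCCO2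
F7 | step 5 | (6R)-4-[(tert-butyldimethylsilyl)oxy]-6-methyl-6-(prop-2-en-1-yl)cyclohexa-2,4-dien-1-one | C=CC[C@@]1(C)C(=O)C=CC(O[Si](C)(C)C(C)(C)C)=C1
F8 | step 5 | (5S)-6-bromo-5-methyl-5-(prop-2-en-1-yl)cyclohex-2-ene-1,4-dione | C=CC[C@@]1(C)C(=O)C=CC(=O)C1Br
F9 | step 5 | tributyl(3-methyl-2-methylidenebutyl)stannane | CCCC[Sn](CCCC)(CCCC)CC(=C)C(C)C
F10 | step 7 | C4 mono(ethylene ketal) of 14 | CC(C)C1=CC[C@@]2(C)C(=O)CCC3(OCCO3)[C@@H]2C1
F11 | step 7 | 1β-alcohol of the C4 ketal | CC(C)C1=CC[C@@]2(C)[C@H](O)CCC3(OCCO3)[C@@H]2C1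
F12 | step 7 | 1β-O-TBS 4-ketone | CC(C)C1=CC[C@@]2(C)[C@H](O[Si](C)(C)C(C)(C)C)CCC(=O)[C@@H]2C1
F13 | step 7 | 1β-O-TBS 4β-acrylate | CC(C)C1=CC[C@@]2(C)[C@H](O[Si](C)(C)C(C)(C)C)CC[C@](C)(OC(=O)C=C)[C@@H]2C1
F14 | step 7 | 1β-O-TBS 4β-cinnamate | CC(C)C1=CC[C@@]2(C)[C@H](O[Si](C)(C)C(C)(C)C)CC[C@](C)(OC(=O)/C=C/c3ccccc3)[C@@H]2C1
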